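**Retrosynthetic overview**

- Feature: in naphthalene ring A (C1', C2', C3', C4', C4a', C8a') the methyl-bearing C2' lies between C1', which carries isoquinoline C7, and C3'–H. Removing C2' contracts ring A to the five-membered ring of a 3-aryl-1-methoxy-1H-indene. Its single C=C (future C1'/C3') marks where one carbon must go back in, and its C1 (future C4') already carries the methoxy group.
- Late stage: the C7–C1' axis is resolved last. Both phenols are released from isopropyl ethers. C2'–CH3 comes from C2'–Br, and C2'–Br comes from dibromocarbene insertion, which forms C1'–C2' and C2'–C3' and takes ring A from five to six members.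
- The easy aryl–vinyl bond (isoquinoline C7 to indene C3) comes from a Negishi coupling. The O-methyl group is installed before any ring nitrogen is present, and everything from there to the ring expansion is run without base, because 1-oxyindenes shift their double bond under base catalysis.
- Ring order: the benzo ring and the five-membered ring arrive with 7-hydroxy-1-indanone. The pyridine ring is closed from 3-methoxybenzyne, acetylacetone and ammonia. Ring A is completed last by enlargement.

Key step: step 11

Assumption: the SMILES is taken as binding (4'-OMe, free 5'-OH and 8-OH). It does not encode the C7–C1' axis, which is taken as M for the ent series (mirror image of the P axis of the dioncophylline A series), so the racemate is made and separated.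

**Step 1**
Reactants: 1 7-hydroxy-1-indanone
Product: 2 7-isopropoxyindan-1-one
Conditions: 2-bromopropane, K2CO3, DMF, 60 °C
Reagents that add atoms: 2-bromopropane, CC(C)Br
Why: Williamson ether synthesis; the isopropyl ether is chosen because, unlike a benzyl ether, it offers no benzylic C–H to the bromine radical of step 2, and BCl3 can later cleave it beside an aryl methyl ether.

**Step 2**
Reactants: 2 7-isopropoxyindan-1-one
Product: 4 3-bromo-7-isopropoxy-1H-inden-1-one, via 3,3-dibromo-7-isopropoxyindan-1-one 3 (not isolated)
Conditions: NBS (2.2 equiv), AIBN (cat.), PhCF3, 85 °C; then Et3N, 0 °C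
Reagents that add atoms: N-bromosuccinimide, O=C1CCC(=O)N1Br
Why: Wohl–Ziegler bromination takes both hydrogens of C3, the only benzylic position, and triethylamine then removes the acidic C2 proton and expels one bromide (E1cB), which is the known indanone to 3-bromoindenone sequence.

**Step 3**
Reactants: 4 3-bromo-7-isopropoxy-1H-inden-1-one
Product: 5 racemic 3-bromo-7-isopropoxy-1H-inden-1-ol
Conditions: NaBH4, CeCl3·7H2O, MeOH/THF, −20 °C; aq NH4Cl quench
Reagents that add atoms: none
Why: Luche reduction delivers hydride to the carbonyl carbon rather than to the bromine-bearing β-carbon and sets C1 as a racemic stereocentre that step 11 erases, and the quench is kept near neutral because inden-1-ols isomerise to indanones under base catalysis.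

**Step 4**
Reactants: 5 racemic 3-bromo-7-isopropoxy-1H-inden-1-ol
Product: 6 racemic 3-bromo-7-isopropoxy-1-methoxy-1H-indene
Conditions: MeOTf, 2,6-di-tert-butyl-4-methylpyridine, CH2Cl2, 0 °C to rt; silica without amine additive
Reagents that add atoms: methyl trifluoromethanesulfonate, COS(=O)(=O)C(F)(F)F
Why: O-methylation with methyl triflate and a hindered pyridine needs no alkoxide, so the acidic allylic-benzylic C1–H is untouched and the alkene stays at C2=C3, and it is done at this stage because no isoquinoline nitrogen is yet present to be quaternised.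

**Step 5**
Reactants: 7 3-methoxy-2-(trimethylsilyl)phenyl trifluoromethanesulfonate; 8 acetylacetone
Product: 11 8-methoxy-1,3-dimethylisoquinoline, via 3-methoxybenzyne 9 (not isolated), via 1-(2-acetyl-3-methoxyphenyl)propan-2-one 10 (not isolated)
Conditions: CsF, MeCN, 80 °C; then 28% aq NH4OH, 60 °C
Reagents that add atoms: ammonia, N
Why: Aryne acyl-alkylation, in which the enolate carbon adds to the aryne carbon remote from OMe, the aryl anion ortho to OMe attacks a ketone and the cyclobutoxide fragments (formal C–C insertion), followed by the classical cyclocondensation of the 1,5-diketone with ammonia, which closes the pyridine ring with OMe at C8.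

**Step 6**
Reactants: 11 8-methoxy-1,3-dimethylisoquinoline
Product: 12 1,3-dimethylisoquinolin-8-ol
Conditions: 48% aq HBr, AcOH, 120 °C; then NaHCO3 to pH 8
Reagents that add atoms: none
Why: Acidic aryl methyl ether cleavage (SN2 attack of bromide on the protonated ether) is tolerated by the fully aromatic heterocycle and frees the phenol that steers the next bromination.

**Step 7**
Reactants: 12 1,3-dimethylisoquinolin-8-ol
Product: 13 7-bromo-1,3-dimethylisoquinolin-8-ol
Conditions: NBS (1.0 equiv), iPr2NH (cat.), CH2Cl2, 0 °C
Reagents that add atoms: N-bromosuccinimide, O=C1CCC(=O)N1Br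
Why: Amine-mediated ortho-selective bromination of phenols, in which the N-bromoamine formed in situ hydrogen-bonds to the phenol and hands bromine to the only free ortho position C7, as in the known conversion of 1-naphthol into 2-bromo-1-naphthol under these conditions.

**Step 8**
Reactants: 13 7-bromo-1,3-dimethylisoquinolin-8-ol
Product: 14 7-bromo-8-isopropoxy-1,3-dimethylisoquinoline
Conditions: 2-bromopropane, K2CO3, DMF, 70 °C
Reagents that add atoms: 2-bromopropane, CC(C)Br
Why: Williamson ether synthesis; the phenoxide is far more nucleophilic than a nitrogen flanked by two methyl groups, and a secondary halide does not quaternise such a nitrogen.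

**Step 9**
Reactants: 14 7-bromo-8-isopropoxy-1,3-dimethylisoquinoline; 6 racemic 3-bromo-7-isopropoxy-1-methoxy-1H-indene
Product: 17 racemic 8-isopropoxy-7-(7-isopropoxy-1-methoxy-1H-inden-3-yl)-1,3-dimethylisoquinoline, via 7-lithio-8-isopropoxy-1,3-dimethylisoquinoline 15 (not isolated), via (8-isopropoxy-1,3-dimethylisoquinolin-7-yl)zinc chloride 16 (not isolated)
Conditions: 14, n-BuLi, THF, −78 °C, 10 min; ZnCl2, −78 °C to rt; then 6, Pd2(dba)3 (cat.), SPhos, THF, 50 °C
Reagents that add atoms: none
Why: Bromine–lithium exchange at −78 °C outruns deprotonation of the C1 and C3 methyl groups, immediate transmetalation gives a weakly basic arylzinc, and the Negishi coupling with the vinyl bromide needs no added base, so the C1–H of the methoxyindene is left alone and the alkene stays between C2 and C3.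

**Step 10**
Reactants: 18 bromoform
Product: 19 phenyl(tribromomethyl)mercury
Conditions: PhHgCl, KOtBu, benzene, 5 °C
Reagents that add atoms: phenylmercury chloride, Cl[Hg]c1ccccc1
Why: Deprotonation of bromoform in the presence of the mercury halide replaces chloride at mercury by the tribromomethyl group faster than bromide is lost, which is the standard preparation of this neutral carbene-transfer reagent.

**Step 11**
Reactants: 17 racemic 8-isopropoxy-7-(7-isopropoxy-1-methoxy-1H-inden-3-yl)-1,3-dimethylisoquinoline; 19 phenyl(tribromomethyl)mercury
Product: 21 racemic 7-(2-bromo-5-isopropoxy-4-methoxynaphthalen-1-yl)-8-isopropoxy-1,3-dimethylisoquinoline, via gem-dibromocyclopropane adduct 20 (not isolated)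
Conditions: 19 (2 equiv, two portions), benzene, 80 °C; aq NaHCO3 wash
Reagents that add atoms: phenyl(tribromomethyl)mercury 19, BrC(Br)(Br)[Hg]c1ccccc1
Why: At 80 °C 19 releases dibromocarbene without any base (phenylmercury bromide separates), and the electrophilic singlet carbene adds in a [2+1] cheletropic manner to the only alkene of 17, C2=C3, closing the three-membered ring of 20 and forming the future C1'–C2' and C2'–C3' bonds. The fused cyclopropane then ionises with loss of the endo bromide in a disrotatory two-electron electrocyclic opening that breaks the old C2–C3 bond and enlarges the five-membered ring to six, the allyl cation being stabilised at C1' by two aryl groups. Loss of the proton geminal to the methoxy group aromatises ring A with no oxidant, and the HBr rests on the isoquinoline nitrogen until the bicarbonate wash. The closest known reaction type is the dihalocarbene ring expansion of indenes to 2-halonaphthalenes. The stereocentres of 17 and 20 vanish, and the C7–C1' bond becomes a stereogenic axis without any controlling element, so 21 should form as a racemate. The step needs chemoselectivity for the alkene over the nitrogen (shielded by the C1 and C3 methyl groups) and over the α-oxy C–H bonds, and above all a fixed alkene position: alkoxide or phase-transfer hydroxide would move the double bond by 1,3-proton shift to the more nucleophilic enol ether isomer and lead to the 3'-bromo isomer, which the neutral mercurial avoids.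

**Step 12**
Reactants: 21 racemic 7-(2-bromo-5-isopropoxy-4-methoxynaphthalen-1-yl)-8-isopropoxy-1,3-dimethylisoquinoline
Product: 22 racemic 8-isopropoxy-7-(5-isopropoxy-4-methoxy-2-methylnaphthalen-1-yl)-1,3-dimethylisoquinoline
Conditions: trimethylboroxine, Pd(OAc)2 (cat.), SPhos, K2CO3, dioxane/H2O, 100 °C
Reagents that add atoms: trimethylboroxine, CB1OB(C)OB(C)O1
Why: Suzuki–Miyaura methylation, in which the bulky electron-rich phosphine helps zerovalent palladium insert into the ortho-crowded C2'–Br bond, while the ethers and the heterocycle are inert.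

**Step 13**
Reactants: 22 racemic 8-isopropoxy-7-(5-isopropoxy-4-methoxy-2-methylnaphthalen-1-yl)-1,3-dimethylisoquinoline
Product: 23 racemic 7-(5-hydroxy-4-methoxy-2-methylnaphthalen-1-yl)-1,3-dimethylisoquinolin-8-ol
Conditions: BCl3 (6 equiv), CH2Cl2, −10 °C to rt; MeOH, then aq NaHCO3
Reagents that add atoms: none
Why: Lewis acid ether cleavage; BCl3 removes secondary alkyl groups from aryl ethers by an SN1-like path much faster than methyl groups, so both phenols should be freed and 4'-OMe kept if time and temperature are limited.

**Step 14**
Reactants: 23 racemic 7-(5-hydroxy-4-methoxy-2-methylnaphthalen-1-yl)-1,3-dimethylisoquinolin-8-ol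
Product: 24 (M)-7-(5-hydroxy-4-methoxy-2-methylnaphthalen-1-yl)-1,3-dimethylisoquinolin-8-ol (target)
Conditions: preparative HPLC, Chiralcel OD-H, n-hexane/iPrOH, rt
Reagents that add atoms: none
Why: Enantiomer separation on a cellulose carbamate phase; the axis is flanked by 8-OH, 2'-CH3 and the fused ring at C8a' and should not rotate at room temperature, and the M enantiomer is to be assigned by circular dichroism.

**Compound list**

| No. | Name | SMILES | Role |
|---|---|---|---|
| 1 | 7-hydroxy-1-indanone | O=C1CCc2cccc(O)c12 | starting material |
| 2 | 7-isopropoxyindan-1-one | O=C1CCc2cccc(OC(C)C)c12 | intermediate |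
| 3 | 3,3-dibromo-7-isopropoxyindan-1-one | O=C1CC(Br)(Br)c2cccc(OC(C)C)c12 | intermediate |
| 4 | 3-bromo-7-isopropoxy-1H-inden-1-one | O=C1C=C(Br)c2cccc(OC(C)C)c12 | intermediate |
| 5 | racemic 3-bromo-7-isopropoxy-1H-inden-1-ol | OC1C=C(Br)c2cccc(OC(C)C)c12 | intermediate |
| 6 | racemic 3-bromo-7-isopropoxy-1-methoxy-1H-indene | COC1C=C(Br)c2cccc(OC(C)C)c12 | intermediate |
| 7 | 3-methoxy-2-(trimethylsilyl)phenyl trifluoromethanesulfonate | COc1cccc(OS(=O)(=O)C(F)(F)F)c1[Si](C)(C)C | starting material |
| 8 | acetylacetone | CC(=O)CC(C)=O | starting material |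
| 9 | 3-methoxybenzyne | COC1=CC=CC#C1 | intermediate |
| 10 | 1-(2-acetyl-3-methoxyphenyl)propan-2-one | COc1cccc(CC(C)=O)c1C(C)=O | intermediate |
| 11 | 8-methoxy-1,3-dimethylisoquinoline | COc1cccc2cc(C)nc(C)c12 | intermediate |
| 12 | 1,3-dimethylisoquinolin-8-ol | Cc1cc2cccc(O)c2c(C)n1 | intermediate |
| 13 | 7-bromo-1,3-dimethylisoquinolin-8-ol | Cc1cc2ccc(Br)c(O)c2c(C)n1 | intermediate |
| 14 | 7-bromo-8-isopropoxy-1,3-dimethylisoquinoline | Cc1cc2ccc(Br)c(OC(C)C)c2c(C)n1 | intermediate |
| 15 | 7-lithio-8-isopropoxy-1,3-dimethylisoquinoline | [Li]c1ccc2cc(C)nc(C)c2c1OC(C)C | intermediate |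
| 16 | (8-isopropoxy-1,3-dimethylisoquinolin-7-yl)zinc chloride | Cl[Zn]c1ccc2cc(C)nc(C)c2c1OC(C)C | intermediate |
| 17 | racemic 8-isopropoxy-7-(7-isopropoxy-1-methoxy-1H-inden-3-yl)-1,3-dimethylisoquinoline | COC1C=C(c2ccc3cc(C)nc(C)c3c2OC(C)C)c2cccc(OC(C)C)c12 | intermediate |
| 18 | bromoform | BrC(Br)Br | starting material |
| 19 | phenyl(tribromomethyl)mercury | BrC(Br)(Br)[Hg]c1ccccc1 | intermediate |
| 20 | gem-dibromocyclopropane adduct of 17 across C2=C3 (racemic, mixture of diastereomers) | COC1C2C(Br)(Br)C2(c3ccc4cc(C)nc(C)c4c3OC(C)C)c5cccc(OC(C)C)c15 | intermediate |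
| 21 | racemic 7-(2-bromo-5-isopropoxy-4-methoxynaphthalen-1-yl)-8-isopropoxy-1,3-dimethylisoquinoline | COc1cc(Br)c(-c2ccc3cc(C)nc(C)c3c2OC(C)C)c2cccc(OC(C)C)c12 | intermediate |
| 22 | racemic 8-isopropoxy-7-(5-isopropoxy-4-methoxy-2-methylnaphthalen-1-yl)-1,3-dimethylisoquinoline | COc1cc(C)c(-c2ccc3cc(C)nc(C)c3c2OC(C)C)c2cccc(OC(C)C)c12 | intermediate |
| 23 | racemic 7-(5-hydroxy-4-methoxy-2-methylnaphthalen-1-yl)-1,3-dimethylisoquinolin-8-ol | COc1cc(C)c(-c2ccc3cc(C)nc(C)c3c2O)c2cccc(O)c12 | intermediate |
| 24 | (M)-7-(5-hydroxy-4-methoxy-2-methylnaphthalen-1-yl)-1,3-dimethylisoquinolin-8-ol (axis not expressible in SMILES) | COc1cc(C)c(-c2ccc3cc(C)nc(C)c3c2O)c2cccc(O)c12 | target |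

Total step count: 14 (13 reactions and one separation).
Longest linear sequence: 9 steps (1–4, 9, 11–14; the branch 5–8, 9, 11–14 is equally long).

**Steps most likely to fail**

**Step 11.** Carbene transfer to the crowded trisubstituted alkene may be slower than loss of the carbene to the ring nitrogen or to insertion into the α-oxy C–H bonds of the isopropyl groups. Part of the substrate may also leave solution as its hydrobromide.

The fallback enlarges the ring before the isoquinoline is attached, and sets out from 6.
- PhHgCCl2Br in benzene at 80 °C should transfer dichlorocarbene to the nitrogen-free bromoalkene and give the bromodichlorocyclopropane adduct F1.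
- On heating in toluene at 110 °C (AgBF4 if ionisation lags), this adduct should lose the endo chloride and the proton next to the methoxy group to give 1-bromo-2-chloro-5-isopropoxy-4-methoxynaphthalene F2.
- Negishi coupling with the zinc reagent 16 (Pd2(dba)3, SPhos, THF, 50 °C) should occur at the C–Br bond only and give 7-(2-chloro-5-isopropoxy-4-methoxynaphthalen-1-yl)-8-isopropoxy-1,3-dimethylisoquinoline F3.
- Negishi methylation of the C–Cl bond (MeZnCl, Pd(OAc)2, SPhos, THF, 65 °C) comes back to the route at 22.

The price is that the biaryl bond is then made in its crowded form.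

**Step 9.** Proton transfer from the acidic C1 methyl group to the aryllithium before zinc arrives would erode the coupling. So would a 1,3-proton shift in the methoxyindene set off by residual carbanion.

The fallback uses no carbanion at all, and sets out from 14.
- Pd(PPh3)4-catalysed stannylation with Me3SnSnMe3 (toluene, 110 °C) should give 8-isopropoxy-1,3-dimethyl-7-(trimethylstannyl)isoquinoline F4.
- Neutral Stille coupling of this stannane with 6 (Pd(PPh3)4, CuCl, LiCl, DMSO, 60 °C) comes back to the route at 17.

**Step 7.** Attack of the brominating agent para to the hydroxyl group (C5), or twofold bromination, would spoil the regiochemistry on which the C7 linkage depends.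

The fallback replaces electrophilic substitution by a directed C–H borylation, and sets out from 12.
- Dehydrogenative silylation with Et2SiH2 ([Ir(cod)Cl]2 cat., THF, rt) should give 8-(diethylsilyloxy)-1,3-dimethylisoquinoline F5.
- Silyl-directed ortho borylation ([Ir(cod)Cl]2, dtbpy, B2pin2, THF, 80 °C) should give 8-(diethylsilyloxy)-1,3-dimethyl-7-(4,4,5,5-tetramethyl-1,3,2-dioxaborolan-2-yl)isoquinoline F6.
- CuBr2 in MeOH/H2O at 80 °C should replace boron by bromine and strip the silyl group, coming back to the route at 13.

**Further compounds**
F1 | step 11 | bromodichlorocyclopropane adduct of 6 across C2=C3 (racemic) | COC1C2C(Cl)(Cl)C2(Br)c3cccc(OC(C)C)c13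
F2 | step 11 | 1-bromo-2-chloro-5-isopropoxy-4-methoxynaphthalene | COc1cc(Cl)c(Br)c2cccc(OC(C)C)c12
F3 | step 11 | racemic 7-(2-chloro-5-isopropoxy-4-methoxynaphthalen-1-yl)-8-isopropoxy-1,3-dimethylisoquinoline | COc1cc(Cl)c(-c2ccc3cc(C)nc(C)c3c2OC(C)C)c2cccc(OC(C)C)c12
F4 | step 9 | 8-isopropoxy-1,3-dimethyl-7-(trimethylstannyl)isoquinoline | Cc1cc2ccc([Sn](C)(C)C)c(OC(C)C)c2c(C)n1
F5 | step 7 | 8-(diethylsilyloxy)-1,3-dimethylisoquinoline | CC[SiH](CC)Oc1cccc2cc(C)nc(C)c12
F6 | step 7 | 8-(diethylsilyloxy)-1,3-dimethyl-7-(4,4,5,5-tetramethyl-1,3,2-dioxaborolan-2-yl)isoquinoline | CC[SiH](CC)Oc1c(B2OC(C)(C)C(C)(C)O2)ccc2cc(C)nc(C)c12
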